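## Retrosynthetic overview

1. Target 21 comes from its methyl ester 20. The phenyldienyl arm is cut back by HWE and Wittig olefinations to the C5 carbaldehyde 16, which is the reduced form of the auxiliary amide 15.
2. The C7 methyl and the C6=C7 alkene come from ketone 13 by enol triflate formation and Negishi coupling. The cyclopentene (second ring) comes from RCM of 12.
3. The trans C3a/C7a pair and C1 come from enone 6 by Cu-catalysed conjugate addition of a but-1-en-2-yl unit, then Pd allylation with a symmetric 1,3-dimethylallyl unit.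
4. Key step: enone 6, already carrying both vicinal quaternary carbons, comes from two-electron reduction and double C-methylation of the aromatic ester-amide 3. The six-membered ring (first ring) is the former benzene ring.
5. Arene 3 comes from aminocarbonylation of bromoarene 1 with the prolinol-derived amine 2.

The auxiliary, equally available in both hands, is used in step 2 as the enantiomer that delivers the drawn configuration. Assumption: the facial sense of (S)-BINAP in step 5 is taken by analogy with Pd/BINAP ketone-enolate allylations. If it runs the other way, the equally available antipode is used and nothing else changes.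

## Route

Step 1
Reactants: 1 methyl 2-bromo-4-methoxybenzoate; 2 2-(methoxymethyl)pyrrolidine (a single enantiomer, of the sense that gives 6 as drawn)
Product: 3 methyl 4-methoxy-2-{[2-(methoxymethyl)pyrrolidin-1-yl]carbonyl}benzoate
Conditions: CO (1 atm), Pd(OAc)2 (2 mol %), Xantphos (4 mol %), Na2CO3, toluene, 90 °C
Reagents that add atoms: carbon monoxide, [C-]#[O+]
Why: Pd-catalysed aminocarbonylation of the aryl bromide places the auxiliary amide ortho to the ester and meta to OMe without any regiochemical ambiguity, and no ring stereocentre is formed.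

Step 2
Reactants: 3 methyl 4-methoxy-2-{[2-(methoxymethyl)pyrrolidin-1-yl]carbonyl}benzoate
Product: 6 methyl (1R,6S)-1,6-dimethyl-6-{[2-(methoxymethyl)pyrrolidin-1-yl]carbonyl}-4-oxocyclohex-2-ene-1-carboxylate (the two methyls cis, ester and amide cis), via dilithium bis-enolate of 3 4 (not isolated), via methyl (1R,6S)-4-methoxy-1,6-dimethyl-6-{[2-(methoxymethyl)pyrrolidin-1-yl]carbonyl}cyclohexa-2,4-diene-1-carboxylate 5 (not isolated)
Conditions: Li (2.2 equiv), NH3/THF, −78 °C; MeI (5 equiv), −78 °C to rt; then 1 M HCl, THF, rt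
Reagents that add atoms: iodomethane, CI; water, O
Why: Proposed new method: two-electron reduction of the 1,2-diacylarene stores both electrons in the two carbonyl groups as the non-aromatic o-quinodimethane-type bis-enolate 4 (the 1,2-dihydrophthalate reduction mode; with no proton source the para-OMe is not expelled), the more nucleophilic Li-chelated amide enolate is methylated first on the face left open by the auxiliary, the remaining ester trienolate is then α-methylated anti to the bulky amide so that the two methyls end up cis, and mild acid protonates the 2-methoxydiene 5 at its CH terminus next to the amide-bearing carbon to give the conjugated enone; the closest known reactions are the asymmetric Birch reduction–alkylation of prolinol benzamides and the reductive bis-alkylation of (hetero)aromatic diesters.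

Step 3
Reactants: 6 enone from step 2; 7 2-bromobut-1-ene
Product: 9 methyl (1R,2R,6S)-2-(but-1-en-2-yl)-1,6-dimethyl-6-{[2-(methoxymethyl)pyrrolidin-1-yl]carbonyl}-4-[(trimethylsilyl)oxy]cyclohex-3-ene-1-carboxylate, via but-1-en-2-ylmagnesium bromide 8 (not isolated)
Conditions: 7, Mg, THF; then CuBr·SMe2 (10 mol %), TMSCl, DMPU, 6, THF, −78 °C; Et3N, NaHCO3 work-up
Reagents that add atoms: chlorotrimethylsilane, C[Si](C)(C)Cl
Why: In this TMSCl-accelerated Cu-catalysed conjugate addition the alkenyl group enters on the face carrying the two methyls, opposite the cis ester and amide, which sets C2 (future C3a) and fixes the enolate regiochemistry as the silyl enol ether.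

Step 4
Reactants: 10 (E)-pent-3-en-2-ol (racemic)
Product: 11 (E)-pent-3-en-2-yl methyl carbonate (racemic)
Conditions: ClCO2Me, pyridine, CH2Cl2, 0 °C
Reagents that add atoms: methyl chloroformate, COC(=O)Cl
Why: This is a simple O-acylation, and the racemate suffices because ionisation in step 5 gives a symmetric π-allyl unit.

Step 5
Reactants: 9 silyl enol ether; 11 (E)-pent-3-en-2-yl methyl carbonate
Product: 12 methyl (1R,2R,3S,6S)-2-(but-1-en-2-yl)-1,6-dimethyl-6-{[2-(methoxymethyl)pyrrolidin-1-yl]carbonyl}-4-oxo-3-[(2R,3E)-pent-3-en-2-yl]cyclohexane-1-carboxylate (C2 and C3 substituents trans)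
Conditions: Pd2(dba)3 (2.5 mol %), (S)-BINAP (6 mol %), TBAT (20 mol %), THF, 0 °C to rt
Reagents that add atoms: none
Why: In this Tsuji–Trost allylic alkylation 11 ionises to the symmetric syn,syn-1,3-dimethylallyl-Pd cation, the released methoxide unmasks the regiodefined enolate of 9, the enolate attacks anti to the neighbouring butenyl group (trans, and also the thermodynamic diequatorial epimer at this α-carbon), and the chiral ligand selects the allyl terminus and so sets the side-chain (R) centre (future C1).

Step 6
Reactants: 12 allylated ketone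
Product: 13 methyl (1R,3aR,4R,5S,7aS)-3-ethyl-1,4,5-trimethyl-5-{[2-(methoxymethyl)pyrrolidin-1-yl]carbonyl}-7-oxo-3a,4,5,6,7,7a-hexahydro-1H-indene-4-carboxylate (trans ring fusion)
Conditions: Hoveyda–Grubbs II (5–10 mol %), toluene, 80 °C, Ar sparge
Reagents that add atoms: none
Why: Ring-closing metathesis joins the propenyl and 1,1-disubstituted alkenes at a bond remote from the fusion carbons, so the diequatorial trans relationship passes unchanged into the trans-hydrindenone, and loss of propene drives the closure.

Step 7
Reactants: 13 bicyclic ketone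
Product: 14 methyl (1R,3aR,4R,5S,7aS)-3-ethyl-1,4,5-trimethyl-5-{[2-(methoxymethyl)pyrrolidin-1-yl]carbonyl}-7-{[(trifluoromethyl)sulfonyl]oxy}-3a,4,5,7a-tetrahydro-1H-indene-4-carboxylate
Conditions: KHMDS, THF, −78 °C; PhNTf2, −78 to 0 °C
Reagents that add atoms: N-phenylbis(trifluoromethanesulfonimide), O=S(=O)(N(c1ccccc1)S(=O)(=O)C(F)(F)F)C(F)(F)F
Why: Kinetic enolisation takes the C6 methylene rather than the tertiary, doubly branched C7a–H (which would put an alkene at the trans fusion), and O-sulfonylation gives the C6=C7 enol triflate with no stereocentre touched.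

Step 8
Reactants: 14 enol triflate
Product: 15 methyl (1R,3aR,4R,5S,7aS)-3-ethyl-1,4,5,7-tetramethyl-5-{[2-(methoxymethyl)pyrrolidin-1-yl]carbonyl}-3a,4,5,7a-tetrahydro-1H-indene-4-carboxylate
Conditions: Me2Zn, Pd(dppf)Cl2 (5 mol %), THF, 50 °C
Reagents that add atoms: dimethylzinc, C[Zn]C
Why: Negishi coupling replaces OTf by methyl with retention of the alkene position, and both the ester and the amide are inert to Me2Zn.

Step 9
Reactants: 15 amide ester
Product: 16 methyl (1R,3aR,4R,5S,7aS)-3-ethyl-5-formyl-1,4,5,7-tetramethyl-3a,4,5,7a-tetrahydro-1H-indene-4-carboxylate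
Conditions: Cp2Zr(H)Cl (2 equiv), THF, rt; H2O/SiO2 work-up
Reagents that add atoms: water, O
Why: Schwartz-reagent reduction of the tertiary amide stops at the zirconated hemiaminal/iminium stage, which hydrolyses to the aldehyde, while the hindered methyl ester and the two trisubstituted alkenes are left alone and the non-enolisable C5 cannot epimerise.

Step 10
Reactants: 16 aldehyde; 17 2-(triphenylphosphoranylidene)propanal
Product: 18 methyl (1R,3aR,4R,5R,7aS)-3-ethyl-1,4,5,7-tetramethyl-5-[(1E)-2-methyl-3-oxoprop-1-en-1-yl]-3a,4,5,7a-tetrahydro-1H-indene-4-carboxylate (same spatial arrangement at C5; only the CIP descriptor changes)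
Conditions: toluene, 110 °C, 24–48 h
Reagents that add atoms: none
Why: Wittig olefination with a stabilised ylide gives the (E)-trisubstituted enal under thermodynamic control of oxaphosphetane formation.

Step 11
Reactants: 18 enal; 19 diethyl benzylphosphonate
Product: 20 methyl (1R,3aR,4R,5S,7aS)-3-ethyl-1,4,5,7-tetramethyl-5-[(1E,3E)-2-methyl-4-phenylbuta-1,3-dien-1-yl]-3a,4,5,7a-tetrahydro-1H-indene-4-carboxylate
Conditions: 19, NaH, THF, 0 °C; then 18, 0 °C to rt
Reagents that add atoms: none
Why: Horner–Wadsworth–Emmons olefination with the benzyl phosphonate anion gives the (E)-styryl double bond and completes the dienyl arm.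

Step 12
Reactants: 20 methyl ester
Product: 21 zyggomphic acid B, (1R,3aR,4R,5S,7aS)-3-ethyl-1,4,5,7-tetramethyl-5-[(1E,3E)-2-methyl-4-phenylbuta-1,3-dien-1-yl]-3a,4,5,7a-tetrahydro-1H-indene-4-carboxylic acid
Conditions: EtSNa, DMF, 90 °C; then dilute aq. HCl to pH 3
Reagents that add atoms: none
Why: SN2 dealkylation at the ester methyl group (BAl2) bypasses the blocked acyl carbon flanked by a quaternary and a tertiary centre and avoids the strong acid that could lactonise the acid onto a ring alkene.

## Compound list

1 | methyl 2-bromo-4-methoxybenzoate | COC(=O)c1ccc(OC)cc1Br | starting material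
2 | 2-(methoxymethyl)pyrrolidine (single enantiomer; auxiliary stereochemistry not shown here or in the compounds that carry it) | COCC1CCCN1 | starting material
3 | methyl 4-methoxy-2-{[2-(methoxymethyl)pyrrolidin-1-yl]carbonyl}benzoate | COC(=O)c1ccc(OC)cc1C(=O)N1CCCC1COC | intermediate
4 | dilithium bis-enolate of 3 (o-quinodimethane type) | [Li+].[Li+].COC1=CC(=C([O-])N2CCCC2COC)C(=C([O-])OC)C=C1 | intermediate
5 | methyl (1R,6S)-4-methoxy-1,6-dimethyl-6-(auxiliary carbonyl)cyclohexa-2,4-diene-1-carboxylate | COC1=C[C@](C)(C(=O)N2CCCC2COC)[C@](C)(C(=O)OC)C=C1 | intermediate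
6 | methyl (1R,6S)-1,6-dimethyl-6-(auxiliary carbonyl)-4-oxocyclohex-2-ene-1-carboxylate | O=C1C=C[C@@](C)(C(=O)OC)[C@@](C)(C(=O)N2CCCC2COC)C1 | intermediate
7 | 2-bromobut-1-ene | C=C(Br)CC | starting material
8 | but-1-en-2-ylmagnesium bromide | C=C([Mg]Br)CC | intermediate
9 | methyl (1R,2R,6S)-2-(but-1-en-2-yl)-1,6-dimethyl-6-(auxiliary carbonyl)-4-(trimethylsilyloxy)cyclohex-3-ene-1-carboxylate | C[Si](C)(C)OC1=C[C@H](C(=C)CC)[C@@](C)(C(=O)OC)[C@@](C)(C(=O)N2CCCC2COC)C1 | intermediate
10 | (E)-pent-3-en-2-ol (racemic) | C/C=C/C(C)O | starting material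
11 | (E)-pent-3-en-2-yl methyl carbonate (racemic) | C/C=C/C(C)OC(=O)OC | intermediate
12 | methyl (1R,2R,3S,6S)-2-(but-1-en-2-yl)-1,6-dimethyl-6-(auxiliary carbonyl)-4-oxo-3-[(2R,3E)-pent-3-en-2-yl]cyclohexane-1-carboxylate | C/C=C/[C@@H](C)[C@@H]1C(=O)C[C@](C)(C(=O)N2CCCC2COC)[C@](C)(C(=O)OC)[C@H]1C(=C)CC | intermediate
13 | methyl (1R,3aR,4R,5S,7aS)-3-ethyl-1,4,5-trimethyl-5-(auxiliary carbonyl)-7-oxo-3a,4,5,6,7,7a-hexahydro-1H-indene-4-carboxylate | CCC1=C[C@@H](C)[C@@H]2C(=O)C[C@](C)(C(=O)N3CCCC3COC)[C@](C)(C(=O)OC)[C@@H]12 | intermediate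
14 | C7 enol triflate of 13 | CCC1=C[C@@H](C)[C@@H]2C(OS(=O)(=O)C(F)(F)F)=C[C@](C)(C(=O)N3CCCC3COC)[C@](C)(C(=O)OC)[C@@H]12 | intermediate
15 | methyl (1R,3aR,4R,5S,7aS)-3-ethyl-1,4,5,7-tetramethyl-5-(auxiliary carbonyl)-3a,4,5,7a-tetrahydro-1H-indene-4-carboxylate | CCC1=C[C@@H](C)[C@@H]2C(C)=C[C@](C)(C(=O)N3CCCC3COC)[C@](C)(C(=O)OC)[C@@H]12 | intermediate
16 | methyl (1R,3aR,4R,5S,7aS)-3-ethyl-5-formyl-1,4,5,7-tetramethyl-3a,4,5,7a-tetrahydro-1H-indene-4-carboxylate | CCC1=C[C@@H](C)[C@@H]2C(C)=C[C@](C)(C=O)[C@](C)(C(=O)OC)[C@@H]12 | intermediate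
17 | 2-(triphenylphosphoranylidene)propanal | CC(C=O)=P(c1ccccc1)(c1ccccc1)c1ccccc1 | starting material
18 | methyl (1R,3aR,4R,5R,7aS)-3-ethyl-1,4,5,7-tetramethyl-5-[(1E)-2-methyl-3-oxoprop-1-enyl]-3a,4,5,7a-tetrahydro-1H-indene-4-carboxylate | CCC1=C[C@@H](C)[C@@H]2C(C)=C[C@](C)(/C=C(C)/C=O)[C@](C)(C(=O)OC)[C@@H]12 | intermediate
19 | diethyl benzylphosphonate | CCOP(=O)(Cc1ccccc1)OCC | starting material
20 | zyggomphic acid B methyl ester | CCC1=C[C@@H](C)[C@@H]2C(C)=C[C@](C)(/C=C(C)/C=C/c3ccccc3)[C@](C)(C(=O)OC)[C@@H]12 | intermediate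
21 | zyggomphic acid B | CCC1=C[C@@H](C)[C@@H]2C(C)=C[C@](C)(/C=C(C)/C=C/c3ccccc3)[C@](C)(C(=O)O)[C@@H]12 | target

## Step count and risks

Total step count: 12. Longest linear sequence: 11 (steps 1–3 and 5–12; step 4 is a one-step side branch).

The three steps most likely to fail:

**Step 2.** The risks are γ- rather than α-methylation of the trienolate, trans-dimethyl product, and weak auxiliary control.

The fallback sets out from 3 and returns at 5. The two C–C bond formations are separated. Arene 3 is reduced as before, but only one equivalent of MeI is added and the mixture is quenched with NH4Cl. This gives the mono-methylated dihydroarene methyl (6S)-4-methoxy-6-methyl-6-{[2-(methoxymethyl)pyrrolidin-1-yl]carbonyl}cyclohexa-2,4-diene-1-carboxylate F1.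

The C6 diastereomers of F1 can be separated because the auxiliary makes them diastereomeric. The second quaternary centre is then made in its own deprotonative alkylation of the extended ester enolate (KHMDS, MeI, THF/DMPU), anti to the amide. Counter-ion and additive can be tuned freely at this stage. The product is 5, which is hydrolysed to 6.

**Step 5.** The risks are low reactivity of the hindered enolate, elimination of the π-allyl unit to pentadiene, and a ligand/substrate mismatch at the side-chain centre.

The fallback sets out from 9 and returns at 13. The side-chain centre is set by substrate control in three operations before the ring closure: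

- Mukaiyama aldol of 9 with acetaldehyde (TiCl4) gives the 3-(1-hydroxyethyl) ketone F2.
- Mesylation and DBU elimination give the (E)-3-ethylidene ketone F3, in which allylic strain holds the butenyl group axial.
- A vinyl cuprate adds to the exocyclic enone anti to that group, and base equilibration of the α-carbon gives the trans 3-[(2R)-but-3-en-2-yl] ketone F4.
- RCM of F4 delivers 13.

**Step 9.** The risk is that the axial amide, flanked by a quaternary carbon, resists the bulky zirconium hydride.

The fallback sets out from 15 and returns at 16. The auxiliary is expelled by neighbouring-group participation, not by external hydride. I2 in THF/H2O engages the β,γ-alkene, and the amide oxygen closes onto C7 to give the bridged iodolactone (C7–O–C(=O)–C5, iodine on C6) F5 with release of the amine. DIBAL-H at −78 °C reduces the strained lactone to the iodolactol F6. Zinc then triggers a Vasella-type reductive fragmentation that restores the C6=C7 alkene and opens the lactol to aldehyde 16.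

## Further compounds

F1 | step 2 | methyl (6S)-4-methoxy-6-methyl-6-{[2-(methoxymethyl)pyrrolidin-1-yl]carbonyl}cyclohexa-2,4-diene-1-carboxylate (C1 epimers) | COC1=C[C@](C)(C(=O)N2CCCC2COC)C(C(=O)OC)C=C1
F2 | step 5 | 3-(1-hydroxyethyl) ketone, ring configuration as in 12, carbinol epimers | CC(O)[C@@H]1C(=O)C[C@](C)(C(=O)N2CCCC2COC)[C@](C)(C(=O)OC)[C@H]1C(=C)CC
F3 | step 5 | (E)-3-ethylidene ketone, remaining ring configuration as in 12 | C/C=C1/C(=O)C[C@](C)(C(=O)N2CCCC2COC)[C@](C)(C(=O)OC)[C@H]1C(=C)CC
F4 | step 5 | 3-[(2R)-but-3-en-2-yl] ketone, ring configuration as in 12 | C=C[C@@H](C)[C@@H]1C(=O)C[C@](C)(C(=O)N2CCCC2COC)[C@](C)(C(=O)OC)[C@H]1C(=C)CC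
F5 | step 9 | bridged C5-carbonyl/C7-oxygen γ-lactone with axial C6 iodide, methyl ester retained | CCC1=C[C@@H](C)[C@@H]2[C@]3(C)OC(=O)[C@@](C)([C@@H]3I)[C@](C)(C(=O)OC)[C@@H]12
F6 | step 9 | corresponding iodolactol (anomers) | CCC1=C[C@@H](C)[C@@H]2[C@]3(C)OC(O)[C@@](C)([C@@H]3I)[C@](C)(C(=O)OC)[C@@H]12
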